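**Assumption:** position labels in the text use daucane numbering (C1 = quaternary C–CH3; C2, C3 = ring CH2; C4 = C(OH)(i‑Pr); C5 = ring‑fusion CH; C6 = CH–O; C7 = CH2; C8(CH3)=C9; C10 = CH2), and β is the face of the C1 methyl. Ferutinin is then 1β‑Me, 4β‑OH, 5α‑H, 6α‑O‑aroyl, i.e. (3R,3aS,4S,8aR) in azulene nomenclature.

## Retrosynthetic overview
1. C6–O ester: ferutinin ⇒ jaeschkeanadiol + 4‑acetoxybenzoyl chloride; the phenol is unmasked last.
2. C6–OH/C7–H ⇒ ring 1,3‑diene (Cu‑catalysed protoboration/oxidation); C4 carbinol ⇒ cyclopentanone + isopropyl nucleophile.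
3. C1–CH3 and C5–H ⇒ achiral bicyclic trienone, by enantioselective conjugate methylation and protonation (sets absolute configuration and the trans ring fusion).
4. Trienone ⇒ aryl diazoketone: both rings form in one operation. A Rh carbene closes the five‑membered ring onto the p‑tolyl ring while the benzene ring expands to the seven‑membered ring; the para‑methyl becomes the C8 vinyl methyl.
5. Diazoketone ⇒ 3‑(4‑methylphenyl)propanoic acid + diazomethane.

## Forward route

**Step 1**
Reactants: 1, 3‑(4‑methylphenyl)propanoic acid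
Product: 2, 1‑diazo‑4‑(4‑methylphenyl)butan‑2‑one
Conditions: (COCl)2, cat. DMF, CH2Cl2, 0 °C → rt; concentrate; CH2N2 (3 equiv), Et2O, 0 °C
Reagents that add atoms: diazomethane, C=[N+]=[N-]
Why: Acylation of diazomethane by the in situ acid chloride (Arndt–Eistert‑type diazoketone synthesis), with excess CH2N2 scavenging HCl; no stereocentre is formed.

**Step 2**
Reactants: 2, 1‑diazo‑4‑(4‑methylphenyl)butan‑2‑one
Product: 3, 6‑methyl‑3,4‑dihydroazulen‑1(2H)‑one (cyclopentenone conjugated to the tetrasubstituted ring‑fusion C=C; ring CH2 on the β‑fusion carbon; methyl‑bearing 1,3‑diene in the seven‑membered ring)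
Conditions: Rh2(OAc)4 (0.5 mol %), CH2Cl2, reflux, slow addition of 2; then Et3N (1 equiv), rt
Reagents that add atoms: none
Why: Intramolecular Buchner reaction: the Rh carbene cyclopropanates the ipso/ortho bond of the tolyl ring, the norcaradiene opens electrocyclically to the cycloheptatriene, and Et3N moves the triene into conjugation (Scott azulenone synthesis); the product is achiral.

**Step 3**
Reactants: 3, 6‑methyl‑3,4‑dihydroazulen‑1(2H)‑one
Product: 4, (3aR,8aR)‑3a,6‑dimethyl‑3,3a,4,8a‑tetrahydroazulen‑1(2H)‑one (trans‑fused; C1 methyl β, C5–H α; C6=C7–C8(Me)=C9 diene)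
Conditions: Me3Al (2 equiv), CuTC (5 mol %), chiral biphenol/bis(1‑phenylethyl)amine phosphoramidite L* (10 mol %), Et2O, −30 °C; MeOH quench at −78 °C, Rochelle salt work‑up; use crude
Reagents that add atoms: trimethylaluminium, C[Al](C)C
Why: Proposed new method: Cu‑catalysed asymmetric conjugate addition of Me3Al to a tetrasubstituted, cross‑conjugated cyclopentenone (Al activates the carbonyl, the chiral Cu–Me π‑complex transfers methyl to the only β‑carbon, C1, and the resulting aluminium trienolate is stabilised by the ring diene); the closest known reactions are Alexakis/Hoveyda‑type asymmetric conjugate additions of Me3Al to β,β‑disubstituted cyclic enones and Me2CuLi additions to 2,3‑disubstituted cyclopentenones; the ligand sets C1 (its enantiomer is chosen empirically to give 1R‑type, "8aR" in ferutinin), and kinetic α‑protonation of the trienolate anti to the new quasi‑axial methyl should give the trans fusion, which the ~70° ring torsion of the cyclohepta‑1,3‑diene also accommodates best.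

**Step 4**
Reactants: 4, (3aR,8aR)‑3a,6‑dimethyl‑3,3a,4,8a‑tetrahydroazulen‑1(2H)‑one
Product: 5, (1R,3aR,8aR)‑3a,6‑dimethyl‑1‑(propan‑2‑yl)‑1,2,3,3a,4,8a‑hexahydroazulen‑1‑ol (4β‑OH, 4α‑i‑Pr)
Conditions: i‑PrMgCl, anhydrous CeCl3, THF, −78 °C
Reagents that add atoms: isopropylmagnesium chloride, CC(C)[Mg]Cl
Why: Organocerium 1,2‑addition (suppresses enolisation of the acidic C5–H and β‑hydride reduction); the nucleophile attacks the α‑face, on the side of H5 and away from the β‑oriented C6 and C1 methyl, giving OH cis to the methyl.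

**Step 5**
Reactants: 5, the diene carbinol from step 4
Product: 6, jaeschkeanadiol, (3R,3aS,4S,8aR)‑6,8a‑dimethyl‑3‑(propan‑2‑yl)‑1,2,3,3a,4,5,8,8a‑octahydroazulene‑3,4‑diol (4β,6α‑diol, 5α‑H, Δ8)
Conditions: B2pin2 (1.2 equiv), CuCl (5 mol %), Xantphos (5 mol %), NaOt‑Bu (10 mol %), MeOH (2 equiv), THF, 0 °C; then NaOH, H2O2, 0 °C → rt
Reagents that add atoms: hydrogen peroxide, OO (oxygen of the C6–OH); B2pin2, CC1(C)OB(OC1(C)C)B1OC(C)(C)C(C)(C)O1, is transient and leaves no atoms
Why: Cu‑catalysed protoboration of a 2‑substituted 1,3‑diene: Cu–Bpin adds across the less substituted C6=C7 bond with boron at the diene terminus C6, the allyl‑copper is protonated at C7 (leaving C8=C9), and boron enters from the α‑face (side of H5, anti to the quaternary C4 and the C1 methyl), so stereoretentive oxidation gives the 6α‑alcohol.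

**Step 6**
Reactants: 6, jaeschkeanadiol; 7, 4‑acetoxybenzoyl chloride
Product: 8, (3R,3aS,4S,8aR)‑3‑hydroxy‑6,8a‑dimethyl‑3‑(propan‑2‑yl)‑1,2,3,3a,4,5,8,8a‑octahydroazulen‑4‑yl 4‑(acetyloxy)benzoate
Conditions: 7 (1.5 equiv), pyridine, cat. DMAP, CH2Cl2, 0 °C → rt
Reagents that add atoms: 4‑acetoxybenzoyl chloride (7), CC(=O)Oc1ccc(C(=O)Cl)cc1
Why: DMAP‑catalysed acylation is selective for the secondary C6–OH over the unreactive tertiary C4–OH; no stereocentre is touched.

**Step 7**
Reactants: 8, the acetate‑protected ester from step 6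
Product: 9, ferutinin, (3R,3aS,4S,8aR)‑3‑hydroxy‑6,8a‑dimethyl‑3‑(propan‑2‑yl)‑1,2,3,3a,4,5,8,8a‑octahydroazulen‑4‑yl 4‑hydroxybenzoate
Conditions: K2CO3 (1 equiv), MeOH, 0 °C, 30 min
Reagents that add atoms: none
Why: Chemoselective methanolysis of the aryl acetate, which is far more labile than the hindered secondary aroate (further deactivated once the phenoxide forms); stereocentres are unaffected.

## Compound list
1 | 3‑(4‑methylphenyl)propanoic acid | Cc1ccc(CCC(=O)O)cc1 | starting material
2 | 1‑diazo‑4‑(4‑methylphenyl)butan‑2‑one | Cc1ccc(CCC(=O)C=[N+]=[N-])cc1 | intermediate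
3 | 6‑methyl‑3,4‑dihydroazulen‑1(2H)‑one | CC1=CCC2=C(C=C1)C(=O)CC2 | intermediate
4 | (3aR,8aR)‑3a,6‑dimethyl‑3,3a,4,8a‑tetrahydroazulen‑1(2H)‑one | CC1=CC[C@@]2(C)CCC(=O)[C@@H]2C=C1 | intermediate
5 | (1R,3aR,8aR)‑3a,6‑dimethyl‑1‑(propan‑2‑yl)‑1,2,3,3a,4,8a‑hexahydroazulen‑1‑ol | CC1=CC[C@@]2(C)CC[C@@](O)(C(C)C)[C@@H]2C=C1 | intermediate
6 | jaeschkeanadiol, (3R,3aS,4S,8aR)‑6,8a‑dimethyl‑3‑(propan‑2‑yl)‑1,2,3,3a,4,5,8,8a‑octahydroazulene‑3,4‑diol | CC1=CC[C@@]2(C)CC[C@@](O)(C(C)C)[C@@H]2[C@@H](O)C1 | intermediate
7 | 4‑acetoxybenzoyl chloride | CC(=O)Oc1ccc(C(=O)Cl)cc1 | starting material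
8 | ferutinin O‑acetate (4‑acetoxybenzoate of 6) | CC1=CC[C@@]2(C)CC[C@@](O)(C(C)C)[C@@H]2[C@@H](OC(=O)c2ccc(OC(C)=O)cc2)C1 | intermediate
9 | ferutinin | CC1=CC[C@@]2(C)CC[C@@](O)(C(C)C)[C@@H]2[C@@H](OC(=O)c2ccc(O)cc2)C1 | target

The ring‑fusion CH descriptor changes from R (4, 5) to S (6, 8, 9) only because the CIP priorities change when C6 gains oxygen; the geometry is the same.

## Summary
Total steps: 7. Longest linear sequence: 7 (from 1; compound 7 is purchased).

Steps most likely to fail:
1. **Step 3** (reactivity and ee on a tetrasubstituted enone; trans‑selective protonation). Fallback: racemic methylation with Me2CuLi/TMSCl, isolating the silyl trienol ether and protonating it separately to control the ring fusion, then obtain the single enantiomer by lipase‑mediated kinetic resolution (acylation at C6–OH) of rac‑6.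
2. **Step 5** (site and 1,2‑ versus 1,4‑selectivity of the diene protoboration). Fallback: VO(acac)2/TBHP epoxidation of C6=C7 directed by the homoallylic C4–OH, Pd(0)/HCO2H hydrogenolysis of the vinyl epoxide to the 6β‑ol, then Mitsunobu esterification with 4‑acetoxybenzoic acid with inversion to reach 8 directly.
3. **Step 4** (enolisation of the doubly activated C5–H or reduction instead of addition). Fallback: add isopropenylcerium (sp2 nucleophile, no β‑hydride), carry the isopropenyl group through step 5, and hydrogenate the 1,1‑disubstituted alkene selectively (Wilkinson's catalyst) at the diol stage.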